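Two numbers are asked of this flask, target and side product, and I reckon both from one ratio.

common to all: starting material 0.73 M
- south: second substrate 0.73 M; free catalyst 0.49 mM; run made earlier
- south-east: second substrate 0.73 M; free catalyst 1.1 mM; run made earlier
- north-east: second substrate 1.5 M; free catalyst 0.73 mM; run made earlier
- flask: second substrate 0.730 M; free catalyst 0.73 mM; time 40 h

- south (time / h: side product / %, target / %): 5.00: 27.1, 36.7; 10.0: 45.6, 49.1; 15.0: 47.7, 51.1; 20.0: 48.9, 52.0; 25.0: 48.5, 51.8; 30.0: 48.7, 51.7
- south-east (time / h: side product / %, target / %): 2.00: 12.9, 42.0; 6.00: 29.2, 66.7; 12.0: 30.1, 69.6; 20.0: 30.1, 70.1; 25.0: 30.2, 70.4; 30.0: 30.8, 68.9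
- north-east (time / h: side product / %, target / %): 3.00: 16.4, 35.9; 8.00: 37.4, 56.3; 15.0: 41.4, 58.4; 25.0: 41.2, 59.5; 30.0: 40.1, 59.0

(scatter of a reading: 0.5 percentage points)

- percent here means starting material units held: one side product counts as two

- concentration of side product at 40 h, in M
- concentration of target at 40 h, in M

In the south run, target and side product together hold 101% of the charge at 20.0 h. The flask runs longer than that, so I take it as finished and watch the split, not the clock. From south to south-east the free catalyst charge grows by a factor 2.24 and the plateau ratio of target to side product by 2.19. So, with starting material and second substrate held at these charges, I freeze that ratio divided by the catalyst charged, which the two runs read as 2.14 /mM: this is my split per catalyst, a selectivity factor taken per unit of catalyst.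

Two extreme versions of the flask are easy. A lean one behaves like south and ends with target fraction 0.515; a rich one behaves like south-east and ends with 0.700. With the same second substrate, the flask's catalyst charge is more than south's and less than south-east's, so I place the flask between them. The split per catalyst places it: the ratio is 1.56, so I expect target fraction 0.610 and side fraction 0.390.

The forecast gives 0.143 M side product and 0.444 M target, on the ground that “The ratio is almost proportional to catalyst”.

The flask gives 0.143 M side product and 0.443 M target, which are fractions 0.393 and 0.607 of the charge.

    starting material + free catalyst ⇌ catalyst intermediate A (K = 7.90 /M, k = 0.180 /M/s)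
    catalyst intermediate A → free catalyst + target (k = 0.140 /s)
    second substrate + free catalyst ⇌ catalyst intermediate B (K = 190 /M, k = 0.270 /M/s)
    catalyst intermediate B → free catalyst + second product (k = 0.560 /s)
    starting material + target → side product (k = 8.40 × 10⁻⁵ /M/s)

At 10.0 h the flask's starting material is down to 1.49% of the charge, and at 400 h the flask still holds 0.143 M side product. A neighbour flask charged with 0.440 mM free catalyst has a ratio of 0.943 by the split per catalyst, hence target fraction 0.485, and at 40.0 h it holds 49.0% target.

All runs stem from a simulated flask with constants of no real substance.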